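**Retrosynthetic overview**
1. The E-styryl C=C is cut by Horner–Wadsworth–Emmons olefination into the aldehyde on the quaternary cyclohexene carbon C1 and the 8-phosphonomethyl derivative of coumarin B.
2. Both pyranone rings come from salicylaldehydes by Wittig–lactonisation; each formyl group is placed ortho to a free phenol, so no C6/C8 choice on a finished coumarin arises.
3. Feature: C8 of coumarin A, bonded to cyclohexene C2, sits between C8a (O1) and C7 (OMe) with the C5 methoxy para to it. This is a 2-alkyl-3-silyloxy-5-methoxyphenol, so the arene of coumarin A is grown on C2 from a siloxyalkyne and 3-methoxycyclobutenone.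
4. The siloxyalkyne comes from the cis formyl ester by Kowalski homologation; the cyclohexene with its C1/C2 relationship comes from Claisen ring contraction of the acrylate of methacrolein dimer, resolved as an aminal.
5. Ring order: cyclohexene (step 2), arene of coumarin A (step 7), pyranone A (step 9); pyranone B is closed separately (step 15) and joined at step 16.

Key step: step 7

Assumption: methacrolein dimer 1 is used as the commercial racemate, so 3 and 4 are racemic and the single enantiomer is secured at step 3; which aminal diastereomer carries the (1R,6S) ring is to be assigned by X-ray crystallography.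

**Step 1**
Reactants: 1 methacrolein dimer (racemic 2,5-dimethyl-3,4-dihydro-2H-pyran-2-carbaldehyde); 2 methyl (triphenylphosphoranylidene)acetate
Product: 3 methyl (2E)-3-(2,5-dimethyl-3,4-dihydro-2H-pyran-2-yl)prop-2-enoate (racemic)
Conditions: 2 (1.2 equiv), PhMe, 90 °C
Reagents that add atoms: methyl (triphenylphosphoranylidene)acetate (2), COC(=O)C=P(c1ccccc1)(c1ccccc1)c1ccccc1
Why: Wittig olefination with the ester-stabilised ylide is E-selective, and the aldehyde has no α-hydrogen, so the enol ether and the quaternary centre are untouched.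

**Step 2**
Reactants: 3 methyl (2E)-3-(2,5-dimethyl-3,4-dihydro-2H-pyran-2-yl)prop-2-enoate
Product: 4 methyl (1R*,6S*)-6-formyl-3,6-dimethylcyclohex-2-ene-1-carboxylate (racemic; formyl cis to ester)
Conditions: 1,2-Cl2C6H4, BHT (cat.), 230 °C, sealed tube
Reagents that add atoms: none
Why: Claisen rearrangement of the cyclic allyl vinyl ether (ring contraction of a 2-alkenyl-dihydropyran), in which the two-carbon tether forces a boat-like transition state, so the pyran C2 configuration is relayed to the new quaternary carbon and the ester of the E-alkene should end cis to the formyl group.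

**Step 3**
Reactants: 4 methyl (1R*,6S*)-6-formyl-3,6-dimethylcyclohex-2-ene-1-carboxylate; 5 (1R,2R)-N,N'-dimethyl-1,2-diphenylethane-1,2-diamine
Product: 6 methyl (1R,6S)-6-[(4R,5R)-1,3-dimethyl-4,5-diphenylimidazolidin-2-yl]-3,6-dimethylcyclohex-2-ene-1-carboxylate
Conditions: 5 (1.0 equiv), 4 Å molecular sieves, Et2O, rt; chromatography on Et3N-deactivated SiO2 to separate the two diastereomers
Reagents that add atoms: (1R,2R)-N,N'-dimethyl-1,2-diphenylethane-1,2-diamine (5), CN[C@H](c1ccccc1)[C@H](NC)c1ccccc1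
Why: Aminal formation with a C2-symmetric secondary diamine creates no new stereocentre, so the two enantiomers of 4 give two diastereomers that should separate on silica (resolution of an aldehyde through diastereomeric aminals); the (1R,6S) series is selected here and not set.

**Step 4**
Reactants: 6 methyl (1R,6S)-6-[(4R,5R)-1,3-dimethyl-4,5-diphenylimidazolidin-2-yl]-3,6-dimethylcyclohex-2-ene-1-carboxylate
Product: 8 methyl (1R,6S)-6-(1,3-dioxolan-2-yl)-3,6-dimethylcyclohex-2-ene-1-carboxylate, via free aldehyde 7 (not isolated)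
Conditions: 1 M aq HCl, Et2O, 0 °C; organic phase then HOCH2CH2OH, pyridinium p-toluenesulfonate (cat.), PhH, reflux, Dean–Stark
Reagents that add atoms: ethylene glycol, OCCO
Why: Aminals hydrolyse in cold dilute acid much faster than the ester or the ring alkene react, and the freed non-enolisable aldehyde is then protected by acid-catalysed acetalisation without exposing the ester α-centre to base.

**Step 5**
Reactants: 8 methyl (1R,6S)-6-(1,3-dioxolan-2-yl)-3,6-dimethylcyclohex-2-ene-1-carboxylate
Product: 11 2-{(1S,2S)-1,4-dimethyl-2-[(triisopropylsilyloxy)ethynyl]cyclohex-3-en-1-yl}-1,3-dioxolane (alkynyl cis to dioxolanyl), via dibromoenolate 9 (not isolated), via lithium ynolate 10 (not isolated)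
Conditions: CH2Br2, lithium 2,2,6,6-tetramethylpiperidide, THF, −78 °C; n-BuLi, −78 → 0 °C; i-Pr3SiCl, −78 °C → rt
Reagents that add atoms: dibromomethane, BrCBr; chlorotriisopropylsilane, CC(C)[Si](Cl)(C(C)C)C(C)C
Why: Kowalski ester homologation, in which LiCHBr2 adds to the ester, the dibromoketone is enolised at its CHBr2 carbon (which shields the ring stereocentre), bromine–lithium exchange and 1,2-shift give the ynolate, and the bulky silyl chloride traps it on oxygen.

**Step 6**
Reactants: 12 cyclobutane-1,3-dione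
Product: 13 3-methoxycyclobut-2-en-1-one
Conditions: Me3SiCHN2, PhMe/MeOH (9:1), 0 °C
Reagents that add atoms: (trimethylsilyl)diazomethane, C[Si](C)(C)C=[N+]=[N-]
Why: O-methylation of a vinylogous acid by a diazoalkane, since the dione exists as the strongly acidic 3-hydroxycyclobutenone and the neutral conditions avoid the ring cleavage that alkoxide would cause.

**Step 7**
Reactants: 11 2-{(1S,2S)-1,4-dimethyl-2-[(triisopropylsilyloxy)ethynyl]cyclohex-3-en-1-yl}-1,3-dioxolane; 13 3-methoxycyclobut-2-en-1-one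
Product: 18 2-[(1S,6S)-6-(1,3-dioxolan-2-yl)-3,6-dimethylcyclohex-2-en-1-yl]-5-methoxy-3-(triisopropylsilyloxy)phenol (aryl cis to dioxolanyl), via vinylketene 14 (not isolated), via vinylcyclobutenone 15 (not isolated), via dienylketene 16 (not isolated), via cyclohexadienone 17 (not isolated)
Conditions: 13 (1.5 equiv), PhMe, 80 → 130 °C, sealed tube
Reagents that add atoms: 3-methoxycyclobut-2-en-1-one (13), COC1=CC(=O)C1
Why: Heat opens 13 by four-electron electrocyclic ring opening to vinylketene 14, whose ketene C=C adds [2+2] to the siloxyalkyne with the carbonyl carbon bonding to the alkyne carbon that carries the cyclohexenyl group (the nucleophilic carbon β to the silyloxy group), giving 15. A second four-electron opening gives dienylketene 16, which closes the arene by six-electron electrocyclisation between the ketene carbon and the terminal CH2 to give 17, and tautomerisation gives phenol 18; the closest known reaction is the benzannulation of cyclobutenones with siloxyalkynes (Danheiser benzannulation). The bonds formed are the future C8–C8a, C6–C7 and C4a–C8a of coumarin A, with the hydroxyl as the future O1, the silyloxy group as the future 7-methoxy group and the methoxy group of 13 as the 5-methoxy group. No stereocentre is created, and C1 and C2 of the cyclohexene are spectators because the conditions are neutral. The selectivity needed is the orientation of the [2+2] step, which the polarisation of the ynol ether secures. The crowded alkyne terminus and the slower opening of an alkoxy-stabilised cyclobutenone are met by the sealed tube and the temperature ramp.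

**Step 8**
Reactants: 18 2-[(1S,6S)-6-(1,3-dioxolan-2-yl)-3,6-dimethylcyclohex-2-en-1-yl]-5-methoxy-3-(triisopropylsilyloxy)phenol
Product: 19 3-[(1S,6S)-6-(1,3-dioxolan-2-yl)-3,6-dimethylcyclohex-2-en-1-yl]-2-hydroxy-6-methoxy-4-(triisopropylsilyloxy)benzaldehyde
Conditions: MgCl2, Et3N, (CH2O)n, MeCN, 80 °C
Reagents that add atoms: formaldehyde (as paraformaldehyde), C=O
Why: Magnesium phenoxide-directed ortho-formylation (Casnati–Skattebøl) delivers formaldehyde within the chelate to the only free position ortho to the hydroxyl, a second formaldehyde oxidises the benzylic alkoxide, and the silyl ether, acetal and alkene are inert to these conditions.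

**Step 9**
Reactants: 19 3-[(1S,6S)-6-(1,3-dioxolan-2-yl)-3,6-dimethylcyclohex-2-en-1-yl]-2-hydroxy-6-methoxy-4-(triisopropylsilyloxy)benzaldehyde; 2 methyl (triphenylphosphoranylidene)acetate
Product: 21 8-[(1S,6S)-6-(1,3-dioxolan-2-yl)-3,6-dimethylcyclohex-2-en-1-yl]-5-methoxy-7-(triisopropylsilyloxy)-2H-chromen-2-one, via cinnamate ester 20 (not isolated)
Conditions: 2 (1.3 equiv), PhNEt2, 215 °C
Reagents that add atoms: methyl (triphenylphosphoranylidene)acetate (2), COC(=O)C=P(c1ccccc1)(c1ccccc1)c1ccccc1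
Why: Wittig olefination gives the E-cinnamate, which at this temperature isomerises about the double bond and lactonises with loss of methanol to close the pyranone of coumarin A (Wittig–lactonisation coumarin synthesis).

**Step 10**
Reactants: 21 8-[(1S,6S)-6-(1,3-dioxolan-2-yl)-3,6-dimethylcyclohex-2-en-1-yl]-5-methoxy-7-(triisopropylsilyloxy)-2H-chromen-2-one
Product: 23 8-[(1S,6S)-6-(1,3-dioxolan-2-yl)-3,6-dimethylcyclohex-2-en-1-yl]-5,7-dimethoxy-2H-chromen-2-one, via ammonium phenoxide 22 (not isolated)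
Conditions: Bu4NF, THF, 0 °C; then MeI, rt
Reagents that add atoms: iodomethane, CI
Why: Fluoride cleaves the aryl silyl ether to the ammonium phenoxide, which is O-methylated in the same flask (Williamson etherification), and no other nucleophilic site is present.

**Step 11**
Reactants: 23 8-[(1S,6S)-6-(1,3-dioxolan-2-yl)-3,6-dimethylcyclohex-2-en-1-yl]-5,7-dimethoxy-2H-chromen-2-one
Product: 24 (1S,2S)-2-(5,7-dimethoxy-2-oxo-2H-chromen-8-yl)-1,4-dimethylcyclohex-3-ene-1-carbaldehyde (aryl cis to formyl)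
Conditions: 2 M aq HCl, THF, 45 °C
Reagents that add atoms: water, O
Why: Acid hydrolysis of the dioxolane; the aldehyde sits on a quaternary carbon and cannot epimerise, and the lactone and the trisubstituted alkene tolerate dilute acid.

**Step 12**
Reactants: 25 2-hydroxy-4,6-dimethoxybenzaldehyde
Product: 26 2-(hydroxymethyl)-3,5-dimethoxyphenol
Conditions: NaBH4, MeOH/THF, 0 °C
Reagents that add atoms: none
Why: Borohydride reduction of the aldehyde under basic conditions, which keep the electron-rich salicyl alcohol from ionising.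

**Step 13**
Reactants: 26 2-(hydroxymethyl)-3,5-dimethoxyphenol
Product: 28 diethyl [(2-hydroxy-4,6-dimethoxyphenyl)methyl]phosphonate, via quinone methide 27 (not isolated)
Conditions: P(OEt)3, PhMe, 110 °C
Reagents that add atoms: triethyl phosphite, CCOP(OCC)OCC
Why: Thermal loss of water gives the ortho-quinone methide, which the phosphite traps by conjugate addition, and the phosphonium phenoxide is dealkylated by the released water (Michaelis–Arbuzov-type) to the ortho-hydroxybenzyl phosphonate.

**Step 14**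
Reactants: 28 diethyl [(2-hydroxy-4,6-dimethoxyphenyl)methyl]phosphonate
Product: 29 diethyl [(3-formyl-2-hydroxy-4,6-dimethoxyphenyl)methyl]phosphonate
Conditions: MgCl2, Et3N, (CH2O)n, MeCN, 80 °C
Reagents that add atoms: formaldehyde (as paraformaldehyde), C=O
Why: Magnesium phenoxide-directed ortho-formylation (Casnati–Skattebøl) reaches only the one free position ortho to the hydroxyl, which fixes the phosphonomethyl group at the future C8 and the formyl group at the future C4a.

**Step 15**
Reactants: 29 diethyl [(3-formyl-2-hydroxy-4,6-dimethoxyphenyl)methyl]phosphonate; 2 methyl (triphenylphosphoranylidene)acetate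
Product: 31 diethyl [(5,7-dimethoxy-2-oxo-2H-chromen-8-yl)methyl]phosphonate, via cinnamate ester 30 (not isolated)
Conditions: 2 (1.3 equiv), PhNEt2, 215 °C
Reagents that add atoms: methyl (triphenylphosphoranylidene)acetate (2), COC(=O)C=P(c1ccccc1)(c1ccccc1)c1ccccc1
Why: Wittig–lactonisation as in step 9; the stabilised ylide is too weak a base to deprotonate the benzylic phosphonate.

**Step 16**
Reactants: 24 (1S,2S)-2-(5,7-dimethoxy-2-oxo-2H-chromen-8-yl)-1,4-dimethylcyclohex-3-ene-1-carbaldehyde; 31 diethyl [(5,7-dimethoxy-2-oxo-2H-chromen-8-yl)methyl]phosphonate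
Product: 32 8-[(1R,6R)-6-[(E)-2-(5,7-dimethoxy-2-oxo-2H-chromen-8-yl)ethenyl]-3,6-dimethylcyclohex-2-en-1-yl]-5,7-dimethoxy-2H-chromen-2-one (CNP0164660.2)
Conditions: 31 (1.3 equiv), KN(SiMe3)2, THF, −78 °C; then 24, −78 °C → rt
Reagents that add atoms: diethyl [(5,7-dimethoxy-2-oxo-2H-chromen-8-yl)methyl]phosphonate (31), CCOP(=O)(Cc1c(OC)cc(OC)c2ccc(=O)oc12)OCC
Why: Horner–Wadsworth–Emmons olefination, in which the benzylic phosphonate anion adds to the non-enolisable aldehyde and elimination of diethyl phosphate should give the E-styrene; the hindered amide base is not expected to open the lactones, and the C2–H is too weakly acidic to be removed.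

**Compound list**
1 | methacrolein dimer, 2,5-dimethyl-3,4-dihydro-2H-pyran-2-carbaldehyde (racemic) | CC1=COC(C)(C=O)CC1 | starting material
2 | methyl (triphenylphosphoranylidene)acetate | COC(=O)C=P(c1ccccc1)(c1ccccc1)c1ccccc1 | starting material
3 | methyl (2E)-3-(2,5-dimethyl-3,4-dihydro-2H-pyran-2-yl)prop-2-enoate (racemic) | COC(=O)/C=C/C1(C)CCC(C)=CO1 | intermediate
4 | methyl (1R*,6S*)-6-formyl-3,6-dimethylcyclohex-2-ene-1-carboxylate (racemic, formyl cis to ester; both enantiomers written) | CC1=C[C@@H](C(=O)OC)[C@@](C)(C=O)CC1.CC1=C[C@H](C(=O)OC)[C@](C)(C=O)CC1 | intermediate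
5 | (1R,2R)-N,N'-dimethyl-1,2-diphenylethane-1,2-diamine | CN[C@H](c1ccccc1)[C@H](NC)c1ccccc1 | starting material
6 | methyl (1R,6S)-6-[(4R,5R)-1,3-dimethyl-4,5-diphenylimidazolidin-2-yl]-3,6-dimethylcyclohex-2-ene-1-carboxylate | CC1=C[C@@H](C(=O)OC)[C@@](C)(C2N(C)[C@H](c3ccccc3)[C@@H](c3ccccc3)N2C)CC1 | intermediate
7 | methyl (1R,6S)-6-formyl-3,6-dimethylcyclohex-2-ene-1-carboxylate (single enantiomer, not isolated) | CC1=C[C@@H](C(=O)OC)[C@@](C)(C=O)CC1 | intermediate
8 | methyl (1R,6S)-6-(1,3-dioxolan-2-yl)-3,6-dimethylcyclohex-2-ene-1-carboxylate | CC1=C[C@@H](C(=O)OC)[C@@](C)(C2OCCO2)CC1 | intermediate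
9 | lithium 2,2-dibromo-1-[6-(1,3-dioxolan-2-yl)-3,6-dimethylcyclohex-2-en-1-yl]ethenolate (ring stereocentres as in 8, not isolated) | CC1=C[C@@H](C([O-])=C(Br)Br)[C@@](C)(C2OCCO2)CC1.[Li+] | intermediate
10 | lithium 2-[6-(1,3-dioxolan-2-yl)-3,6-dimethylcyclohex-2-en-1-yl]ethynolate (ring stereocentres as in 8, not isolated) | CC1=C[C@@H](C#C[O-])[C@@](C)(C2OCCO2)CC1.[Li+] | intermediate
11 | 2-{(1S,2S)-1,4-dimethyl-2-[(triisopropylsilyloxy)ethynyl]cyclohex-3-en-1-yl}-1,3-dioxolane | CC1=C[C@@H](C#CO[Si](C(C)C)(C(C)C)C(C)C)[C@@](C)(C2OCCO2)CC1 | intermediate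
12 | cyclobutane-1,3-dione | O=C1CC(=O)C1 | starting material
13 | 3-methoxycyclobut-2-en-1-one | COC1=CC(=O)C1 | intermediate
14 | 3-methoxybuta-1,3-dien-1-one (vinylketene, not isolated) | C=C(OC)C=C=O | intermediate
15 | 2-[6-(1,3-dioxolan-2-yl)-3,6-dimethylcyclohex-2-en-1-yl]-4-(1-methoxyethenyl)-3-(triisopropylsilyloxy)cyclobut-2-en-1-one (ring stereocentres as in 11, cyclobutenone C4 unassigned, not isolated) | CC1=C[C@@H](C2=C(O[Si](C(C)C)(C(C)C)C(C)C)C(C(OC)=C)C2=O)[C@@](C)(C2OCCO2)CC1 | intermediate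
16 | 2-[6-(1,3-dioxolan-2-yl)-3,6-dimethylcyclohex-2-en-1-yl]-5-methoxy-3-(triisopropylsilyloxy)hexa-1,3,5-trien-1-one (dienylketene, ring stereocentres as in 11, not isolated) | CC1=C[C@@H](C(=C=O)/C(O[Si](C(C)C)(C(C)C)C(C)C)=C\C(OC)=C)[C@@](C)(C2OCCO2)CC1 | intermediate
17 | 2-[6-(1,3-dioxolan-2-yl)-3,6-dimethylcyclohex-2-en-1-yl]-5-methoxy-3-(triisopropylsilyloxy)cyclohexa-2,4-dien-1-one (ring stereocentres as in 11, not isolated) | CC1=C[C@@H](C2=C(O[Si](C(C)C)(C(C)C)C(C)C)C=C(OC)CC2=O)[C@@](C)(C2OCCO2)CC1 | intermediate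
18 | 2-[(1S,6S)-6-(1,3-dioxolan-2-yl)-3,6-dimethylcyclohex-2-en-1-yl]-5-methoxy-3-(triisopropylsilyloxy)phenol | CC1=C[C@@H](c2c(O)cc(OC)cc2O[Si](C(C)C)(C(C)C)C(C)C)[C@@](C)(C2OCCO2)CC1 | intermediate
19 | 3-[(1S,6S)-6-(1,3-dioxolan-2-yl)-3,6-dimethylcyclohex-2-en-1-yl]-2-hydroxy-6-methoxy-4-(triisopropylsilyloxy)benzaldehyde | CC1=C[C@@H](c2c(O)c(C=O)c(OC)cc2O[Si](C(C)C)(C(C)C)C(C)C)[C@@](C)(C2OCCO2)CC1 | intermediate
20 | methyl (2E)-3-{3-[6-(1,3-dioxolan-2-yl)-3,6-dimethylcyclohex-2-en-1-yl]-2-hydroxy-6-methoxy-4-(triisopropylsilyloxy)phenyl}prop-2-enoate (ring stereocentres as in 19, not isolated) | CC1=C[C@@H](c2c(O)c(/C=C/C(=O)OC)c(OC)cc2O[Si](C(C)C)(C(C)C)C(C)C)[C@@](C)(C2OCCO2)CC1 | intermediate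
21 | 8-[(1S,6S)-6-(1,3-dioxolan-2-yl)-3,6-dimethylcyclohex-2-en-1-yl]-5-methoxy-7-(triisopropylsilyloxy)-2H-chromen-2-one | CC1=C[C@@H](c2c(O[Si](C(C)C)(C(C)C)C(C)C)cc(OC)c3ccc(=O)oc23)[C@@](C)(C2OCCO2)CC1 | intermediate
22 | tetrabutylammonium 8-[6-(1,3-dioxolan-2-yl)-3,6-dimethylcyclohex-2-en-1-yl]-5-methoxy-2-oxo-2H-chromen-7-olate (ring stereocentres as in 21, not isolated) | CC1=C[C@@H](c2c([O-])cc(OC)c3ccc(=O)oc23)[C@@](C)(C2OCCO2)CC1.CCCC[N+](CCCC)(CCCC)CCCC | intermediate
23 | 8-[(1S,6S)-6-(1,3-dioxolan-2-yl)-3,6-dimethylcyclohex-2-en-1-yl]-5,7-dimethoxy-2H-chromen-2-one | CC1=C[C@@H](c2c(OC)cc(OC)c3ccc(=O)oc23)[C@@](C)(C2OCCO2)CC1 | intermediate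
24 | (1S,2S)-2-(5,7-dimethoxy-2-oxo-2H-chromen-8-yl)-1,4-dimethylcyclohex-3-ene-1-carbaldehyde | CC1=C[C@@H](c2c(OC)cc(OC)c3ccc(=O)oc23)[C@@](C)(C=O)CC1 | intermediate
25 | 2-hydroxy-4,6-dimethoxybenzaldehyde | COc1cc(O)c(C=O)c(OC)c1 | starting material
26 | 2-(hydroxymethyl)-3,5-dimethoxyphenol | COc1cc(O)c(CO)c(OC)c1 | intermediate
27 | 3,5-dimethoxy-6-methylidenecyclohexa-2,4-dien-1-one (ortho-quinone methide, not isolated) | C=C1C(=O)C=C(OC)C=C1OC | intermediate
28 | diethyl [(2-hydroxy-4,6-dimethoxyphenyl)methyl]phosphonate | CCOP(=O)(Cc1c(O)cc(OC)cc1OC)OCC | intermediate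
29 | diethyl [(3-formyl-2-hydroxy-4,6-dimethoxyphenyl)methyl]phosphonate | CCOP(=O)(Cc1c(O)c(C=O)c(OC)cc1OC)OCC | intermediate
30 | methyl (2E)-3-{3-[(diethoxyphosphoryl)methyl]-2-hydroxy-4,6-dimethoxyphenyl}prop-2-enoate (not isolated) | CCOP(=O)(Cc1c(O)c(/C=C/C(=O)OC)c(OC)cc1OC)OCC | intermediate
31 | diethyl [(5,7-dimethoxy-2-oxo-2H-chromen-8-yl)methyl]phosphonate | CCOP(=O)(Cc1c(OC)cc(OC)c2ccc(=O)oc12)OCC | intermediate
32 | 8-[(1R,6R)-6-[(E)-2-(5,7-dimethoxy-2-oxo-2H-chromen-8-yl)ethenyl]-3,6-dimethylcyclohex-2-en-1-yl]-5,7-dimethoxy-2H-chromen-2-one | COc1cc(OC)c2ccc(=O)oc2c1/C=C/[C@@]1(C)CCC(C)=C[C@H]1c1c(OC)cc(OC)c2ccc(=O)oc12 | target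

**Step count**
Total steps: 16. Longest linear sequence: 11 (steps 1–5, 7–11 and 16); step 6 and steps 12–15 are side branches.

**Steps most likely to fail**

Step 7. The [2+2] addition may be slow at the alkyne carbon next to the crowded ring, and the alkoxy-substituted vinylketene may be lost by self-condensation or by acylating the product phenol. The fallback gives up growing the arene on C2 and forms the cyclohexene by cycloaddition onto a finished coumarin. It sets out from phosphonate 31, which with KN(SiMe3)2 and methacrolein in THF should give the diene 5,7-dimethoxy-8-[(1E)-3-methylbuta-1,3-dien-1-yl]-2H-chromen-2-one F1. Diels–Alder reaction of F1 with methacrolein in CH2Cl2 at −78 °C would be run under the oxazaborolidinium salt made from the B-(2-methylphenyl) oxazaborolidine of α,α-diphenylprolinol and HN(SO2CF3)2, in the enantiomeric form that leads to the (1S,2S) adduct. With formyl endo and the aryl and methyl groups directing ortho and para, this should give aldehyde 24, where the route is rejoined for step 16.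

Step 5. The lithium amide may remove the allylic α-hydrogen of the hindered ester faster than the carbenoid adds, which would scramble the C2 configuration or move the double bond. The fallback makes the ynolate by oxidation of an acetylide and sets out from ester 8. LiAlH4 in THF at 0 °C should give the alcohol [(1R,6S)-6-(1,3-dioxolan-2-yl)-3,6-dimethylcyclohex-2-en-1-yl]methanol F2. Dess–Martin periodinane with NaHCO3 in CH2Cl2 should give the aldehyde (1R,6S)-6-(1,3-dioxolan-2-yl)-3,6-dimethylcyclohex-2-ene-1-carbaldehyde F3, which is kept cold and free of base. CBr4, PPh3 and Zn in CH2Cl2 should give the dibromoalkene 2-[(1S,2S)-2-(2,2-dibromoethenyl)-1,4-dimethylcyclohex-3-en-1-yl]-1,3-dioxolane F4. n-BuLi (2 equiv) in THF at −78 °C should give the lithium acetylide F5, which LiOOt-Bu oxidises to ynolate 10; i-Pr3SiOTf then gives siloxyalkyne 11, where the route is rejoined.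

Step 16. The stabilised phosphonate anion, flanked by two ortho substituents, may add too slowly to the neopentyl-type aldehyde and be lost by attack on a lactone carbonyl. The fallback olefinates with a lactone-free, more nucleophilic phosphonate and closes pyranone B afterwards. It sets out from aldehyde 24 and phenol phosphonate 28. The dianion of 28 (KN(SiMe3)2, 2.2 equiv, THF) should give the styrene 8-[(1R,6R)-6-[(E)-2-(2-hydroxy-4,6-dimethoxyphenyl)ethenyl]-3,6-dimethylcyclohex-2-en-1-yl]-5,7-dimethoxy-2H-chromen-2-one F6. MgCl2, Et3N and (CH2O)n in MeCN should formylate ortho to the hydroxyl to give the salicylaldehyde F7. Ylide 2 in PhNEt2 at 215 °C should then give, by way of the cinnamate ester F8, the target 32.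

**Further compounds**
F1 | step 7 | 5,7-dimethoxy-8-[(1E)-3-methylbuta-1,3-dien-1-yl]-2H-chromen-2-one | C=C(C)/C=C/c1c(OC)cc(OC)c2ccc(=O)oc12
F2 | step 5 | [(1R,6S)-6-(1,3-dioxolan-2-yl)-3,6-dimethylcyclohex-2-en-1-yl]methanol | CC1=C[C@@H](CO)[C@@](C)(C2OCCO2)CC1
F3 | step 5 | (1R,6S)-6-(1,3-dioxolan-2-yl)-3,6-dimethylcyclohex-2-ene-1-carbaldehyde | CC1=C[C@@H](C=O)[C@@](C)(C2OCCO2)CC1
F4 | step 5 | 2-[(1S,2S)-2-(2,2-dibromoethenyl)-1,4-dimethylcyclohex-3-en-1-yl]-1,3-dioxolane | CC1=C[C@@H](C=C(Br)Br)[C@@](C)(C2OCCO2)CC1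
F5 | step 5 | lithium acetylide of 2-(2-ethynyl-1,4-dimethylcyclohex-3-en-1-yl)-1,3-dioxolane (ring stereocentres as in 11) | CC1=C[C@@H](C#C[Li])[C@@](C)(C2OCCO2)CC1
F6 | step 16 | 8-[(1R,6R)-6-[(E)-2-(2-hydroxy-4,6-dimethoxyphenyl)ethenyl]-3,6-dimethylcyclohex-2-en-1-yl]-5,7-dimethoxy-2H-chromen-2-one | CC1=C[C@@H](c2c(OC)cc(OC)c3ccc(=O)oc23)[C@@](C)(/C=C/c2c(O)cc(OC)cc2OC)CC1
F7 | step 16 | 3-[(E)-2-[(1R,2R)-2-(5,7-dimethoxy-2-oxo-2H-chromen-8-yl)-1,4-dimethylcyclohex-3-en-1-yl]ethenyl]-2-hydroxy-4,6-dimethoxybenzaldehyde | CC1=C[C@@H](c2c(OC)cc(OC)c3ccc(=O)oc23)[C@@](C)(/C=C/c2c(O)c(C=O)c(OC)cc2OC)CC1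
F8 | step 16 | methyl (2E)-3-{3-[(E)-2-[(1R,2R)-2-(5,7-dimethoxy-2-oxo-2H-chromen-8-yl)-1,4-dimethylcyclohex-3-en-1-yl]ethenyl]-2-hydroxy-4,6-dimethoxyphenyl}prop-2-enoate | CC1=C[C@@H](c2c(OC)cc(OC)c3ccc(=O)oc23)[C@@](C)(/C=C/c2c(O)c(/C=C/C(=O)OC)c(OC)cc2OC)CC1
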